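Larch is read at 10 min and cedar at 2.5 min, so the time of reading has to be weighed against the precatalyst charge.

| flask | starting material | second substrate | precatalyst | remark | time |
|---|---|---|---|---|---|
| blue | 0.20 mM | 0.60 mM (in portions, 2) | 20 µM | run made earlier; portions every 80 s |  |
| larch | 0.20 mM | 0.400 mM | 6.0 µM | everything together at the start | 10 min |
| cedar | 0.20 mM | 0.400 mM (in portions, 2) | 20 µM | the portions of second substrate follow each other after 80 s, the first at the start | 2.5 min |

blue run (percent of the starting material charged)

| time / s | target / % |
|---|---|
| 10.0 | 0 |
| 20.0 | 1.4 |
| 30.0 | 3.4 |
| 40.0 | 9.3 |
| 50.0 | 11.0 |

(each reading ± 1 percentage point)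

- the flask that ends with the higher amount of target, in percent of the starting material charged, or "neither" when 2 percentage points or less lies between them (larch / cedar / neither)
- final target, as a percentage of the starting material charged, in larch
- final target, as a percentage of the starting material charged, in cedar

- a reading or a percentage of target counts all its forms, free or not
- no earlier run changes the charge of precatalyst; that part of a forecast is a guess

We carry one rule: target made per unit of precatalyst and time. The blue run rises from 1.4% at 20.0 s to 11.0% at 50.0 s, with 20 µM of precatalyst. That reads as 0.00960 /µM/min, as a fraction of the starting material charged. The scatter puts about 14.7% on this reading.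

We assume that target follows precatalyst times time, and the precatalyst part is a guess. We multiply the rule by that product in each flask. Larch has the larger product, so we expect 57.6% in larch and 48.0% in cedar.

The forecast also chose larch, with 45% in larch and 36% in cedar, and said: “The order in catalyst is a guess”.

The flasks give 58.2% in larch and 52.7% in cedar, so the answer is larch.

    starting material + target → side product (k = 63.6 /M/s)
    catalyst intermediate B → free catalyst + second product (k = 0.217 /s)
    starting material + free catalyst ⇌ catalyst intermediate A (K = 2650 /M, k = 1220 /M/s)
    crystals ⇌ target, rate k4*(cs4 - [target]) while solid is left; crystals form when [target] > cs4 (solubility = 0.0120 mM, k = 2.22 /s)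
    catalyst intermediate A → free catalyst + target (k = 2.58 /s)
    second substrate + free catalyst ⇌ catalyst intermediate B (K = 1630 /M, k = 1140 /M/s)
    precatalyst → free catalyst (k = 0.00868 /s)

Larch leads by 5.5 percentage points, while side product, counted as holding two, stands at 34.1% in larch and 13.0% in cedar. Per unit of precatalyst and time, larch gave 0.00969 /µM/min and cedar 0.0105 /µM/min, against 0.00960 /µM/min from the blue run. For the larch flask read at 2.5 min, the rule gives 14.4%, and that flask holds 15.9%.

The readings stem from a simulated flask with made-up constants; the scatter is artificial.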